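**Plan**

Atom numbers are those of the 2,3-dihydro-1,4-benzodioxine core: O1, C2 (bears the trimethoxyphenyl group), C3 (bears the methyl group), O4, C4a, C5 (OMe), C7 (side chain), C8a.

- Retrosynthetic cuts: the C7–Cα bond of the propenal chain (aryl bromide + acrolein acetal), then the aryl ether bond O1–C8a of the dioxane ring, then the alkyl aryl ether bond O4–C3 (a 2-iodophenol + an α-bromo ketone).
- Forward order: O-alkylation joins the two halves to a racemic α-aryloxy ketone; one flask reduces it under dynamic kinetic resolution and closes the dioxane ring (the only ring made) at O1–C8a; a Heck coupling adds the enal last.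
- Enabling feature: in the open-chain ketone the C3–H is α to the C2 carbonyl and sits on the carbon bearing O4, so C3 equilibrates. The C2 oxygen reaches the iodine-bearing C8a of the guaiacyl ring through a six-membered transition state, and the new O1–C8a bond touches neither stereocentre, so threo maps onto trans.
- Stereochemistry: C2 (S) from the (R,R)-TsDPEN–Ru catalyst; C3 (S) from the dynamic kinetic resolution (Felkin–Anh matched enantiomer of the equilibrating ketone); E-alkene from the Heck β-hydride elimination.
- Helpers: ketone oxidation level at C2 (makes C3 labile, removed by the reduction); ortho iodine (leaves in the ring closure); para bromine (replaced by the side chain).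

Key step: step 4

**Route**

Step 1
Reactants: 1 1-(3,4,5-trimethoxyphenyl)propan-1-one
Product: 2 rac-2-bromo-1-(3,4,5-trimethoxyphenyl)propan-1-one
Conditions: CuBr2 (2.1 equiv), EtOAc/CHCl3 1:1, reflux
Reagents that add atoms: copper(II) bromide, [Cu+2].[Br-].[Br-]
Why: α-bromination of the aryl ketone through its enol with copper(II) bromide, which halogenates the only enolisable carbon and leaves the acyl-deactivated arene alone; the new centre is racemic and is replaced in step 3.

Step 2
Reactants: 3 4-bromo-2-methoxyphenol
Product: 4 4-bromo-2-iodo-6-methoxyphenol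
Conditions: NIS (1.05 equiv), p-TsOH·H2O (10 mol%), MeCN, 0 °C to rt
Reagents that add atoms: N-iodosuccinimide, O=C1CCC(=O)N1I
Why: electrophilic aromatic iodination with acid-activated NIS, directed by the free phenolic OH to its only open ortho position (the para position carries bromine), which places iodine on the carbon that becomes C8a.

Step 3
Reactants: 2 rac-2-bromo-1-(3,4,5-trimethoxyphenyl)propan-1-one; 4 4-bromo-2-iodo-6-methoxyphenol
Product: 5 rac-2-(4-bromo-2-iodo-6-methoxyphenoxy)-1-(3,4,5-trimethoxyphenyl)propan-1-one
Conditions: K2CO3 (1.5 equiv), DMF, rt to 40 °C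
Reagents that add atoms: none
Why: Williamson-type SN2 substitution of the α-keto bromide by the phenoxide of 4, accelerated by the adjacent carbonyl group; the new C3 centre is formed as the racemate on purpose, since step 4 equilibrates it.

Step 4
Reactants: 5 rac-2-(4-bromo-2-iodo-6-methoxyphenoxy)-1-(3,4,5-trimethoxyphenyl)propan-1-one
Product: 7 (2S,3S)-7-bromo-5-methoxy-3-methyl-2-(3,4,5-trimethoxyphenyl)-2,3-dihydro-1,4-benzodioxine, via threo iodo alcohol 6 (not isolated)
Conditions: RuCl[(R,R)-TsDPEN](p-cymene) (2 mol%), HCO2H (3 equiv), DBU (3.5 equiv), MeCN, 40 °C; then MeCN removed, CuI (10 mol%), 1,10-phenanthroline (20 mol%), Cs2CO3 (4 equiv), toluene, 90 °C, same flask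
Reagents that add atoms: none
Why: DBU enolises ketone 5 at C3 (the C3–H is α to the aryl ketone and on the carbon carrying O4), so its two enantiomers interconvert while the Ru–H/N–H form of the catalyst delivers hydride and proton through the outer-sphere six-membered transition state of a Noyori–Ikariya asymmetric transfer hydrogenation, the closest known case being the dynamic kinetic resolution of benzoin-type α-oxygenated aryl ketones. The catalyst should fix the carbonyl face through the CH/π contact between its p-cymene ligand and the trimethoxyphenyl ring and so set C2 as S (the facial sense that gives (R)-1-phenylethanol; the descriptor is S here because C3 outranks the aryl group), and of the equilibrating ketone enantiomers the (3S) one should react faster because hydride then enters anti to the C3–OAr bond (Felkin–Anh polar model), which sets C3 as S and funnels the racemate into threo alcohol 6. Caesium carbonate then forms the C2 alkoxide, the phenanthroline–copper(I) alkoxide adds oxidatively to the ortho C8a–I bond, and C–O reductive elimination (Ullmann-type etherification, known for 2-(2-halophenoxy)ethanols giving 1,4-benzodioxanes) closes the dioxane ring. This single ring closure is six-membered, with the alkoxide oxygen attacking the sp2 carbon C8a and the leaving iodide outside the ring (6-exo type); it makes or breaks no bond at C2 or C3, so threo 6 should become trans 7 with retention at both centres. The step needs iodine to react in preference to bromine: the C–I bond is the weaker one and the only halogen the tethered alkoxide can reach through a six-membered transition state, so the para bromine is kept for step 5. Hydride transfer from formate is irreversible (loss of CO2), which should keep the alcohol from re-equilibrating once formed.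

Step 5
Reactants: 7 (2S,3S)-7-bromo-5-methoxy-3-methyl-2-(3,4,5-trimethoxyphenyl)-2,3-dihydro-1,4-benzodioxine
Product: 9 (E)-3-[(2S,3S)-8-methoxy-2-methyl-3-(3,4,5-trimethoxyphenyl)-2,3-dihydro-1,4-benzodioxin-6-yl]prop-2-enal (target; the side-chain carbon is C7 in the numbering of 7), via enal diethyl acetal 8 (not isolated)
Conditions: acrolein diethyl acetal (3 equiv), Pd(OAc)2 (3 mol%), n-Bu4NOAc (2 equiv), K2CO3 (1.5 equiv), KCl (1 equiv), DMF, 90 °C; then 2 M HCl, rt
Reagents that add atoms: acrolein diethyl acetal (3,3-diethoxyprop-1-ene), C=CC(OCC)OCC; water, O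
Why: Mizoroki–Heck coupling of the one remaining aryl halide with acetal-protected acrolein, in which syn β-hydride elimination toward the benzylic carbon should give the conjugated E-alkene of 8 and dilute acid then unmasks the aldehyde; C2 and C3 carry no acidic hydrogen and are not touched.

**Compound list**

1 | 1-(3,4,5-trimethoxyphenyl)propan-1-one | CCC(=O)c1cc(OC)c(OC)c(OC)c1 | starting material
2 | rac-2-bromo-1-(3,4,5-trimethoxyphenyl)propan-1-one | CC(Br)C(=O)c1cc(OC)c(OC)c(OC)c1 | intermediate
3 | 4-bromo-2-methoxyphenol | COc1cc(Br)ccc1O | starting material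
4 | 4-bromo-2-iodo-6-methoxyphenol | COc1cc(Br)cc(I)c1O | intermediate
5 | rac-2-(4-bromo-2-iodo-6-methoxyphenoxy)-1-(3,4,5-trimethoxyphenyl)propan-1-one | COc1cc(C(=O)C(C)Oc2c(I)cc(Br)cc2OC)cc(OC)c1OC | intermediate
6 | (1S,2S)-2-(4-bromo-2-iodo-6-methoxyphenoxy)-1-(3,4,5-trimethoxyphenyl)propan-1-ol (threo) | COc1cc([C@H](O)[C@@H](Oc2c(I)cc(Br)cc2OC)C)cc(OC)c1OC | intermediate
7 | (2S,3S)-7-bromo-5-methoxy-3-methyl-2-(3,4,5-trimethoxyphenyl)-2,3-dihydro-1,4-benzodioxine (trans) | COc1cc([C@@H]2Oc3cc(Br)cc(OC)c3O[C@H]2C)cc(OC)c1OC | intermediate
8 | (2S,3S)-7-[(1E)-3,3-diethoxyprop-1-en-1-yl]-5-methoxy-3-methyl-2-(3,4,5-trimethoxyphenyl)-2,3-dihydro-1,4-benzodioxine | COc1cc([C@@H]2Oc3cc(/C=C/C(OCC)OCC)cc(OC)c3O[C@H]2C)cc(OC)c1OC | intermediate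
9 | (E)-3-[(2S,3S)-8-methoxy-2-methyl-3-(3,4,5-trimethoxyphenyl)-2,3-dihydro-1,4-benzodioxin-6-yl]prop-2-enal | COc1cc([C@@H]2Oc3cc(/C=C/C=O)cc(OC)c3O[C@H]2C)cc(OC)c1OC | target

Total steps: 5 (step 4 is a one-flask, two-stage operation). Longest linear sequence: 4 steps (1 → 2 → 5 → 7 → 9, or 3 → 4 → 5 → 7 → 9).

**Steps most likely to fail**

Step 4. Two processes may fail: enolisation at C3 may be slow relative to hydride transfer, so that the mismatched ketone enantiomer is reduced and erythro alcohol forms; and the ortho iodine may be lost by reduction with residual formate during the copper stage. The fallback sets out from 4 and comes back at 7; it takes the C3 centre from the chiral pool and removes the need for equilibration. Mitsunobu reaction of 4 with methyl (R)-lactate (PPh3, DIAD, THF) should give, with inversion, methyl (S)-2-(4-bromo-2-iodo-6-methoxyphenoxy)propanoate F1. Aminolysis with MeNHOMe·HCl and AlMe3 in CH2Cl2 gives the Weinreb amide (S)-2-(4-bromo-2-iodo-6-methoxyphenoxy)-N-methoxy-N-methylpropanamide F2. Addition of 3,4,5-trimethoxyphenylmagnesium bromide (from 5-bromo-1,2,3-trimethoxybenzene) at −20 °C gives the single-enantiomer ketone (S)-2-(4-bromo-2-iodo-6-methoxyphenoxy)-1-(3,4,5-trimethoxyphenyl)propan-1-one F3. Transfer hydrogenation of F3 with the same (R,R) catalyst in HCO2H/Et3N 5:2 without DBU (matched case, non-epimerising medium) gives 6, which is isolated, freed from formate and closed to 7 with CuI/1,10-phenanthroline/Cs2CO3 in toluene as in step 4.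

Step 5. β-Hydride elimination may go toward the acetal carbon, which after hydrolysis gives the saturated ester instead of the enal, and oxidative addition of the electron-rich aryl bromide may be slow. The fallback sets out from 7 and comes back at 9. Bromine–lithium exchange (n-BuLi, THF, −78 °C) and quench with DMF gives (2S,3S)-8-methoxy-2-methyl-3-(3,4,5-trimethoxyphenyl)-2,3-dihydro-1,4-benzodioxine-6-carbaldehyde F4. Wittig olefination of F4 with (triphenylphosphoranylidene)acetaldehyde in toluene at 80 °C then gives the E-enal 9.

Step 3. The doubly ortho-substituted phenoxide is a slow nucleophile, so base-induced dehydrobromination of 2 to the aryl vinyl ketone, followed by conjugate addition of the phenoxide at the terminal carbon, may compete with substitution. The fallback sets out from 2 and 4 and comes back at 5; it forms the same ether under neutral conditions. Sodium formate in aqueous ethanol at reflux converts 2 into the formate ester rac-1-oxo-1-(3,4,5-trimethoxyphenyl)propan-2-yl formate F5, which is hydrolysed in the same medium to rac-2-hydroxy-1-(3,4,5-trimethoxyphenyl)propan-1-one F6. Mitsunobu coupling of F6 with 4 (PPh3, DIAD, THF) gives 5.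

**Further compounds**

F1 | step 4 | methyl (S)-2-(4-bromo-2-iodo-6-methoxyphenoxy)propanoate | COC(=O)[C@H](C)Oc1c(I)cc(Br)cc1OC
F2 | step 4 | (S)-2-(4-bromo-2-iodo-6-methoxyphenoxy)-N-methoxy-N-methylpropanamide | CON(C)C(=O)[C@H](C)Oc1c(I)cc(Br)cc1OC
F3 | step 4 | (S)-2-(4-bromo-2-iodo-6-methoxyphenoxy)-1-(3,4,5-trimethoxyphenyl)propan-1-one | COc1cc(C(=O)[C@H](C)Oc2c(I)cc(Br)cc2OC)cc(OC)c1OC
F4 | step 5 | (2S,3S)-8-methoxy-2-methyl-3-(3,4,5-trimethoxyphenyl)-2,3-dihydro-1,4-benzodioxine-6-carbaldehyde | COc1cc([C@@H]2Oc3cc(C=O)cc(OC)c3O[C@H]2C)cc(OC)c1OC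
F5 | step 3 | rac-1-oxo-1-(3,4,5-trimethoxyphenyl)propan-2-yl formate | CC(OC=O)C(=O)c1cc(OC)c(OC)c(OC)c1
F6 | step 3 | rac-2-hydroxy-1-(3,4,5-trimethoxyphenyl)propan-1-one | CC(O)C(=O)c1cc(OC)c(OC)c(OC)c1
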